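**Strategy.** Everything rests on splicing C7 and C8 into a bought eight-membered ring. The ten-membered carbocycle C1–C10 (germacrane numbering) contains the (Z,Z)-diene C10(Me)=C1–C2–C3–C4(Me)=C5 of isoprene dimer and a masked 1,3-diketone at C6/C8. Dichloroketene is added across the C6=C9 silyl enol ether of a cyclooctadienone. The key step then breaks the C6–C9 fusion bond of the resulting 3-silyloxycyclobutanone with O-to-O silyl transfer, expanding the ring from eight to ten atoms and leaving C6 as a free enone carbonyl beside C8 as an enol silane. CBS reductions set C2 and C6; C7, C11 and C8 are relayed from C6 through a tethered chloropyruvate aldol.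

Key step: step 8

Atom labels: ring carbons carry their germacrane numbers in every compound (alkenes C1=C10 and C4=C5, acetates on C2 and C8, lactone oxygen on C6, side chain C11–C13 on C7); in 1–8 the pair C7/C8 is still missing and C6 is bonded to C9.

Assumption: commercial isoprene dimer 1 is used as the 1,5-dimethyl isomer, the minor 1,6-dimethyl isomer having been removed by fractional distillation.

Step 1
Reactants: 1 (1Z,5Z)-1,5-dimethylcycloocta-1,5-diene
Product: 2 (2Z,6Z)-3,7-dimethylcycloocta-2,6-dien-1-one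
Conditions: dirhodium tetrakis(caprolactamate) (1 mol %), tBuOOH (70% aq.), K2CO3, CH2Cl2, rt, stopped at partial conversion
Reagents that add atoms: tert-butyl hydroperoxide, CC(C)(C)OO
Why: Dirhodium-catalysed radical allylic C–H oxidation by tert-butylperoxyl radicals attacks the CH2 next to the CH terminus of a trisubstituted alkene (as 1-methylcycloalkenes give 3-methylcycloalk-2-enones), and the two alkenes of 1 are homotopic, so one mono-enone should result.

Step 2
Reactants: 2 (2Z,6Z)-3,7-dimethylcycloocta-2,6-dien-1-one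
Product: 3 (1S,2Z,6Z)-3,7-dimethylcycloocta-2,6-dien-1-ol
Conditions: (R)-1-methyl-3,3-diphenyltetrahydro-1H,3H-pyrrolo[1,2-c][1,3,2]oxazaborole [(R)-Me-CBS, 20 mol %], catecholborane, toluene, −78 °C
Reagents that add atoms: none
Why: Corey–Bakshi–Shibata reduction, with the alkenyl arm as the large and the CH2 arm as the small substituent, gives 1,2-reduction and sets the carbinol centre (C2 of the target) as S under catalyst control.

Step 3
Reactants: 3 (1S,2Z,6Z)-3,7-dimethylcycloocta-2,6-dien-1-ol
Product: 4 (1S,2Z,6Z)-3,7-dimethylcycloocta-2,6-dien-1-yl acetate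
Conditions: Ac2O, pyridine, 4-(dimethylamino)pyridine (cat.), CH2Cl2, 0 °C
Reagents that add atoms: acetic anhydride, CC(=O)OC(C)=O
Why: Standard acylation installs the C2 acetate of the target, which also deactivates its own allylic C–H and the C1=C10 alkene in steps 4 and 6.

Step 4
Reactants: 4 (1S,2Z,6Z)-3,7-dimethylcycloocta-2,6-dien-1-yl acetate
Product: 5 (1S,2Z,6Z)-3,7-dimethyl-5-oxocycloocta-2,6-dien-1-yl acetate
Conditions: dirhodium tetrakis(caprolactamate) (1 mol %), tBuOOH (70% aq.), K2CO3, CH2Cl2, rt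
Reagents that add atoms: tert-butyl hydroperoxide, CC(C)(C)OO
Why: The same allylic C–H oxidation now falls on C6, the only remaining CH2 that flanks a CH alkene terminus, the acetoxy-bearing C–H being deactivated towards the electrophilic peroxyl radical as in the oxidation of cycloalkenyl acetates to 4-acetoxy-enones.

Step 5
Reactants: 5 (1S,2Z,6Z)-3,7-dimethyl-5-oxocycloocta-2,6-dien-1-yl acetate
Product: 6 (1S,2Z,4E,6Z)-5-(tert-butyldimethylsilyloxy)-3,7-dimethylcycloocta-2,4,6-trien-1-yl acetate
Conditions: tBuMe2SiOTf, Et3N, CH2Cl2, −78 → 0 °C, used at once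
Reagents that add atoms: tert-butyldimethylsilyl trifluoromethanesulfonate, CC(C)(C)[Si](C)(C)OS(=O)(=O)C(F)(F)F
Why: Soft enolisation with O-silylation removes the α′-proton at C9, which is also allylic to C10=C1, and should give the cross-conjugated 2-silyloxy diene rather than the γ-deprotonated isomer.

Step 6
Reactants: 6 (1S,2Z,4E,6Z)-5-(tert-butyldimethylsilyloxy)-3,7-dimethylcycloocta-2,4,6-trien-1-yl acetate
Product: 7 (5S)-10,10-dichloro-1-(tert-butyldimethylsilyloxy)-3,7-dimethyl-9-oxo-cis-bicyclo[6.2.0]deca-2,6-dien-5-yl acetate (both cis-fused diastereomers)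
Conditions: Cl2CHCOCl, Et3N (slow addition), hexane, 0 °C → rt
Reagents that add atoms: dichloroacetyl chloride, O=C(Cl)C(Cl)Cl
Why: Thermal [2+2] cycloaddition of dichloroketene to a silyl enol ether joins nucleophilic C9 to the ketene carbonyl carbon (C8) and C6 to CCl2 (C7) suprafacially (cis fusion); both facial isomers converge in step 8, and C1=C10 is shielded by its methyl group and deactivated by the allylic acetoxy group.

Step 7
Reactants: 7 (5S)-10,10-dichloro-1-(tert-butyldimethylsilyloxy)-3,7-dimethyl-9-oxo-cis-bicyclo[6.2.0]deca-2,6-dien-5-yl acetate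
Product: 8 (5S)-1-(tert-butyldimethylsilyloxy)-3,7-dimethyl-9-oxo-cis-bicyclo[6.2.0]deca-2,6-dien-5-yl acetate (both cis-fused diastereomers)
Conditions: Zn dust, AcOH, iPrOH, 0 °C → rt
Reagents that add atoms: none
Why: Zinc reduction of the α,α-dichloroketone through its zinc enolate, the standard dechlorination of dichloroketene adducts, spares silyl ether, acetate and alkenes and removes the chlorines that would otherwise steer the later fragmentation to the C6–C7 bond.

Step 8
Reactants: 8 (5S)-1-(tert-butyldimethylsilyloxy)-3,7-dimethyl-9-oxo-cis-bicyclo[6.2.0]deca-2,6-dien-5-yl acetate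
Product: 9 (2S)-2-acetoxy-8-(tert-butyldimethylsilyloxy)-4,10-dimethylcyclodeca-1(10),4,8-trien-6-one (germacrane ring numbering; 1(10)Z and 4Z; enol ether cis in the ring)
Conditions: tBuMe2SiOTf (5 mol %), 2,6-di-tert-butyl-4-methylpyridine (5 mol %), CH2Cl2, −78 → −40 °C; then Et3N, filtration through basic alumina
Reagents that add atoms: none
Why: Proposed new method: the silyl cation from tBuMe2SiOTf silylates the cyclobutanone oxygen O8, the lone pair on O6 then pushes out the C6–C9 fusion bond (push–pull, retro-Mukaiyama-aldol fragmentation of a donor–acceptor cyclobutane) to give the C8 silyl dienol ether and the O-silylated C6 ketone, which passes its silyl cation to the next molecule of 8, so the eight-membered ring becomes the ten-membered ring C1–C10 with C7 and C8 inserted. The closest known reactions are the fluoride- or acid-induced desilylative retro-aldol ring expansion of 1-silyloxybicyclo[n.2.0]alkanones to cycloalkane-1,3-diones and the Lewis-acid C2–C3 cleavage of 3-alkoxycyclobutanones; the new element is the O-to-O silyl transfer that leaves the two carbonyls differentiated. No ring is closed: the ten-membered ring arises solely by scission of the bond shared by the four- and eight-membered rings. No stereocentre is created (C6 and C9 become trigonal, C2 is untouched, and the enol ether geometry is erased in step 12). The selectivity needed is cleavage of C6–C9 rather than C6–C7; it is secured by the prior removal of the chlorines (no stabilised C7 anion) and by conjugation of the developing C8=C9 enol ether with C10=C1, while the two (Z)-trisubstituted alkenes take no part and keep their geometry.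

Step 9
Reactants: 9 (2S)-2-acetoxy-8-(tert-butyldimethylsilyloxy)-4,10-dimethylcyclodeca-1(10),4,8-trien-6-one
Product: 10 (2S,6S)-2-acetoxy-8-(tert-butyldimethylsilyloxy)-4,10-dimethylcyclodeca-1(10),4,8-trien-6-ol
Conditions: (R)-1-methyl-3,3-diphenyltetrahydro-1H,3H-pyrrolo[1,2-c][1,3,2]oxazaborole [(R)-Me-CBS, 20 mol %], catecholborane, toluene, −78 °C
Reagents that add atoms: none
Why: Corey–Bakshi–Shibata reduction of the enone carbonyl (large arm C5=C4, small arm C7H2), while C8 is masked as its enol silane, sets C6 under catalyst control with oxygen on the face of the C2 acetoxy group (S here; the same centre is 6R in 15–17, where C7 outranks C5).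

Step 10
Reactants: 11 pyruvic acid
Product: 12 3-chloropyruvic acid
Conditions: SO2Cl2 (1.05 equiv), neat, 25–30 °C
Reagents that add atoms: sulfuryl chloride, O=S(=O)(Cl)Cl
Why: Electrophilic α-chlorination of the methyl ketone through its enol by sulfuryl chloride is the established preparation of chloropyruvic acid.

Step 11
Reactants: 10 (2S,6S)-2-acetoxy-8-(tert-butyldimethylsilyloxy)-4,10-dimethylcyclodeca-1(10),4,8-trien-6-ol; 12 3-chloropyruvic acid
Product: 13 (2S,6S)-2-acetoxy-8-(tert-butyldimethylsilyloxy)-4,10-dimethylcyclodeca-1(10),4,8-trien-6-yl 3-chloro-2-oxopropanoate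
Conditions: N,N'-dicyclohexylcarbodiimide, 4-(dimethylamino)pyridine (10 mol %), CH2Cl2, −20 °C, acid added last
Reagents that add atoms: none
Why: Steglich esterification of the secondary allylic alcohol proceeds with retention at C6 and installs C11–C13 as an electrophilic α-keto ester tether on O6.

Step 12
Reactants: 13 (2S,6S)-2-acetoxy-8-(tert-butyldimethylsilyloxy)-4,10-dimethylcyclodeca-1(10),4,8-trien-6-yl 3-chloro-2-oxopropanoate
Product: 15 (2S,6R,7R,11S)-2-acetoxy-13-chloro-11-hydroxy-8-oxogermacra-1(10)Z,4Z-dien-12,6-olide, via keto ester 14 (not isolated)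
Conditions: HF·pyridine, pyridine, THF, 0 °C; aqueous work-up, no purification; then 2-tert-butylimino-2-diethylamino-1,3-dimethylperhydro-1,3,2-diazaphosphorine (BEMP, 0.2 equiv), THF, 0.005 M, −78 → −30 °C; AcOH quench
Reagents that add atoms: none
Why: Intramolecular aldol addition (5-exo-trig) of the unmasked C8 ketone to the tethered α-keto ester, in which only the C7 enolate can reach C11 through a five-membered transition state, C7 equilibrates α to the ketone to the trans-fused 12,6-lactone, and the dipole-minimised open transition state of the phosphazenium enolate turns the ketone oxygen away from O8, so that 11-OH should end syn to H-7 and CH2Cl syn to C8.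

Step 13
Reactants: 15 (2S,6R,7R,11S)-2-acetoxy-13-chloro-11-hydroxy-8-oxogermacra-1(10)Z,4Z-dien-12,6-olide
Product: 16 (2S,6R,7R,8R,11S)-2-acetoxy-13-chloro-8,11-dihydroxygermacra-1(10)Z,4Z-dien-12,6-olide
Conditions: NaBH4, CeCl3·7H2O, MeOH, −78 °C
Reagents that add atoms: none
Why: Borohydride 1,2-reduction under Luche conditions (which also keep the medium from closing the chlorohydrin to the epoxide) should deliver hydride to the C8 carbonyl from the face opposite the quaternary C11 on C7 (Felkin-type peripheral attack), giving the 8β-alcohol cis to the C7–C11 bond.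

Step 14
Reactants: 16 (2S,6R,7R,8R,11S)-2-acetoxy-13-chloro-8,11-dihydroxygermacra-1(10)Z,4Z-dien-12,6-olide
Product: 17 (2S,6R,7R,8R,11S)-2,8-diacetoxy-13-chloro-11-hydroxygermacra-1(10)Z,4Z-dien-12,6-olide (CNP0182971.4)
Conditions: Ac2O, pyridine, 0 °C → rt
Reagents that add atoms: acetic anhydride, CC(=O)OC(C)=O
Why: Acetylation in pyridine without an acyl-transfer catalyst esterifies the secondary C8 hydroxyl and should leave the hindered tertiary α-hydroxy lactone at C11 free.

**Compound list**

1 | (1Z,5Z)-1,5-dimethylcycloocta-1,5-diene | C/C1=C/CC/C(C)=C\CC1 | starting material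
2 | (2Z,6Z)-3,7-dimethylcycloocta-2,6-dien-1-one | O=C1/C=C(/C)CC/C=C(/C)C1 | intermediate
3 | (1S,2Z,6Z)-3,7-dimethylcycloocta-2,6-dien-1-ol | O[C@@H]1/C=C(/C)CC/C=C(/C)C1 | intermediate
4 | (1S,2Z,6Z)-3,7-dimethylcycloocta-2,6-dien-1-yl acetate | CC(=O)O[C@@H]1/C=C(/C)CC/C=C(/C)C1 | intermediate
5 | (1S,2Z,6Z)-3,7-dimethyl-5-oxocycloocta-2,6-dien-1-yl acetate | CC(=O)O[C@@H]1/C=C(/C)CC(=O)/C=C(/C)C1 | intermediate
6 | (1S,2Z,4E,6Z)-5-(tert-butyldimethylsilyloxy)-3,7-dimethylcycloocta-2,4,6-trien-1-yl acetate | CC(=O)O[C@@H]1/C=C(/C)\C=C(O[Si](C)(C)C(C)(C)C)/C=C(/C)C1 | intermediate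
7 | (5S)-10,10-dichloro-1-(tert-butyldimethylsilyloxy)-3,7-dimethyl-9-oxo-cis-bicyclo[6.2.0]deca-2,6-dien-5-yl acetate (ring-fusion centres cis, both diastereomers, left undefined) | CC(=O)O[C@@H]1/C=C(/C)C2C(=O)C(Cl)(Cl)C2(O[Si](C)(C)C(C)(C)C)/C=C(/C)C1 | intermediate
8 | (5S)-1-(tert-butyldimethylsilyloxy)-3,7-dimethyl-9-oxo-cis-bicyclo[6.2.0]deca-2,6-dien-5-yl acetate (ring-fusion centres cis, both diastereomers, left undefined) | CC(=O)O[C@@H]1/C=C(/C)C2C(=O)CC2(O[Si](C)(C)C(C)(C)C)/C=C(/C)C1 | intermediate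
9 | (2S)-2-acetoxy-8-(tert-butyldimethylsilyloxy)-4,10-dimethylcyclodeca-1(10),4,8-trien-6-one (germacrane ring numbering; enol ether drawn cis in the ring, geometry immaterial) | CC(=O)O[C@@H]1/C=C(/C)\C=C(O[Si](C)(C)C(C)(C)C)/CC(=O)/C=C(/C)C1 | intermediate
10 | (2S,6S)-2-acetoxy-8-(tert-butyldimethylsilyloxy)-4,10-dimethylcyclodeca-1(10),4,8-trien-6-ol | CC(=O)O[C@@H]1/C=C(/C)\C=C(O[Si](C)(C)C(C)(C)C)/C[C@H](O)/C=C(/C)C1 | intermediate
11 | pyruvic acid | CC(=O)C(=O)O | starting material
12 | 3-chloropyruvic acid | O=C(O)C(=O)CCl | intermediate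
13 | (2S,6S)-2-acetoxy-8-(tert-butyldimethylsilyloxy)-4,10-dimethylcyclodeca-1(10),4,8-trien-6-yl 3-chloro-2-oxopropanoate | CC(=O)O[C@@H]1/C=C(/C)\C=C(O[Si](C)(C)C(C)(C)C)/C[C@H](OC(=O)C(=O)CCl)/C=C(/C)C1 | intermediate
14 | (2S,6S)-2-acetoxy-4,10-dimethyl-8-oxocyclodeca-1(10),4-dien-6-yl 3-chloro-2-oxopropanoate | CC(=O)O[C@@H]1/C=C(/C)CC(=O)C[C@H](OC(=O)C(=O)CCl)/C=C(/C)C1 | intermediate
15 | (2S,6R,7R,11S)-2-acetoxy-13-chloro-11-hydroxy-8-oxogermacra-1(10)Z,4Z-dien-12,6-olide | CC(=O)O[C@@H]1/C=C(/C)CC(=O)[C@@H]2[C@@H](/C=C(/C)C1)OC(=O)[C@]2(O)CCl | intermediate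
16 | (2S,6R,7R,8R,11S)-2-acetoxy-13-chloro-8,11-dihydroxygermacra-1(10)Z,4Z-dien-12,6-olide | CC(=O)O[C@@H]1/C=C(/C)C[C@@H](O)[C@@H]2[C@@H](/C=C(/C)C1)OC(=O)[C@]2(O)CCl | intermediate
17 | (2S,6R,7R,8R,11S)-2,8-diacetoxy-13-chloro-11-hydroxygermacra-1(10)Z,4Z-dien-12,6-olide (CNP0182971.4) | CC(=O)O[C@@H]1/C=C(/C)C[C@@H](OC(C)=O)[C@@H]2[C@@H](/C=C(/C)C1)OC(=O)[C@]2(O)CCl | target

**Total step count:** 14. **Longest linear sequence:** 13 (steps 1–9 and 11–14; step 10 is a one-step side branch).

**Steps most likely to fail**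

Step 8. The silyl cation may fail to turn over, or adventitious acid may strip the silyl group, so that the free 1,3-diketone forms and the C6/C8 differentiation is lost. Fallback by known chemistry, setting out from 8: tetrabutylammonium fluoride buffered with AcOH (THF, 0 °C) should effect the precedented desilylative retro-aldol ring expansion to (2S)-4,10-dimethyl-6,8-dioxocyclodeca-1(10),4-dien-2-yl acetate F1. NaBH4 in MeOH–CH2Cl2 at −78 °C reduces the non-conjugated C8 ketone in preference to the enone, giving the 8-hydroxy enone F2 (C8 epimers, of no consequence). Et3SiOTf and 2,6-lutidine give the triethylsilyl ether F3. CBS reduction with the catalyst of step 9 gives the 6S alcohol F4. Steglich esterification with 12 gives the chloropyruvate F5. HF·pyridine frees the C8 alcohol F6, and Dess–Martin periodinane oxidises it to the keto ester 14, which enters the second half of step 12.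

Step 12. The C7 enolate may expel the C6 acyloxy group (E1cB) to a dienone, the acidic chloromethyl ketone may self-condense, or C7 may attack the wrong face of the C11 ketone. Fallback, setting out from 10: NaH and propargyl bromide (THF, −20 → 0 °C) give the O6 propargyl ether F7, whose ether oxygen is a poor leaving group. HF·pyridine then pyrrolidine, Cu(OTf)2 and PPh3 should effect Conia-ene carbocyclisation (5-exo-dig from C7, trans fusion by equilibration) to the 8-oxo 3-methylenetetrahydrofuran F8. CrO3 with 3,5-dimethylpyrazole oxidises the doubly activated O–CH2 to the α-methylene lactone F9. tBuOOH with 1,8-diazabicyclo[5.4.0]undec-7-ene epoxidises only the electron-poor exocyclic alkene, from the face of H-7, giving the 11,13-epoxide F10. LiCl and AcOH in THF open it at C13 to give 15.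

Step 4. Hydrogen abstraction may spread over C3, C9, the methyl groups and the acetoxy-bearing C2–H, and the product may be oxidised further. Fallback, setting out from 4: mCPBA (1 equiv, CH2Cl2, −20 °C) should epoxidise the C4=C5 alkene, which is remote from the deactivating acetoxy group, giving the monoepoxide F11. PhSeNa (from (PhSe)2 and NaBH4, EtOH) opens it at secondary C5 to the hydroxy selenide F12. H2O2 brings about selenoxide syn-elimination away from the carbinol to the tertiary allylic alcohol F13. Pyridinium chlorochromate [C5H5NH][CrO3Cl] effects the Babler–Dauben oxidative 1,3-transposition to 5.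

Further compounds
F1 | step 8 | (2S)-4,10-dimethyl-6,8-dioxocyclodeca-1(10),4-dien-2-yl acetate | CC(=O)O[C@@H]1/C=C(/C)CC(=O)CC(=O)/C=C(/C)C1
F2 | step 8 | (2S)-8-hydroxy-4,10-dimethyl-6-oxocyclodeca-1(10),4-dien-2-yl acetate (C8 epimers) | CC(=O)O[C@@H]1/C=C(/C)CC(O)CC(=O)/C=C(/C)C1
F3 | step 8 | (2S)-4,10-dimethyl-6-oxo-8-(triethylsilyloxy)cyclodeca-1(10),4-dien-2-yl acetate (C8 epimers) | CC(=O)O[C@@H]1/C=C(/C)CC(O[Si](CC)(CC)CC)CC(=O)/C=C(/C)C1
F4 | step 8 | (2S,6S)-6-hydroxy-4,10-dimethyl-8-(triethylsilyloxy)cyclodeca-1(10),4-dien-2-yl acetate (C8 epimers) | CC(=O)O[C@@H]1/C=C(/C)CC(O[Si](CC)(CC)CC)C[C@H](O)/C=C(/C)C1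
F5 | step 8 | (2S,6S)-2-acetoxy-4,10-dimethyl-8-(triethylsilyloxy)cyclodeca-1(10),4-dien-6-yl 3-chloro-2-oxopropanoate (C8 epimers) | CC(=O)O[C@@H]1/C=C(/C)CC(O[Si](CC)(CC)CC)C[C@H](OC(=O)C(=O)CCl)/C=C(/C)C1
F6 | step 8 | (2S,6S)-2-acetoxy-8-hydroxy-4,10-dimethylcyclodeca-1(10),4-dien-6-yl 3-chloro-2-oxopropanoate (C8 epimers) | CC(=O)O[C@@H]1/C=C(/C)CC(O)C[C@H](OC(=O)C(=O)CCl)/C=C(/C)C1
F7 | step 12 | O6 propargyl ether of 10 | CC(=O)O[C@@H]1/C=C(/C)\C=C(O[Si](C)(C)C(C)(C)C)/C[C@H](OCC#C)/C=C(/C)C1
F8 | step 12 | trans-fused 3-methylenetetrahydrofuran (O6–C12H2–C11(=C13H2)–C7) bearing the C8 ketone and the C2 acetate | CC(=O)O[C@@H]1/C=C(/C)CC(=O)[C@@H]2[C@@H](/C=C(/C)C1)OCC2=C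
F9 | step 12 | 2-acetoxy-8-oxogermacra-1(10)Z,4Z,11(13)-trien-12,6-olide (trans-fused; 2S,6R) | CC(=O)O[C@@H]1/C=C(/C)CC(=O)[C@@H]2[C@@H](/C=C(/C)C1)OC(=O)C2=C
F10 | step 12 | 2-acetoxy-11,13-epoxy-8-oxogermacra-1(10)Z,4Z-dien-12,6-olide (epoxide oxygen syn to H-7) | CC(=O)O[C@@H]1/C=C(/C)CC(=O)[C@@H]2[C@@H](/C=C(/C)C1)OC(=O)[C@]23CO3
F11 | step 4 | (1S,2Z)-6,7-epoxy-3,7-dimethylcyclooct-2-en-1-yl acetate (cis-epoxide, both diastereomers) | CC(=O)O[C@@H]1/C=C(/C)CCC2OC2(C)C1
F12 | step 4 | (1S,2Z)-7-hydroxy-3,7-dimethyl-6-(phenylselanyl)cyclooct-2-en-1-yl acetate (diastereomers) | CC(=O)O[C@@H]1/C=C(/C)CCC([Se]c2ccccc2)C(C)(O)C1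
F13 | step 4 | (1S,2Z,5Z)-7-hydroxy-3,7-dimethylcycloocta-2,5-dien-1-yl acetate (C7 epimers) | CC(=O)O[C@@H]1/C=C(/C)C/C=C\C(C)(O)C1
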